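**Plan**

- The quinone ring is read as the doubly enolised form of a cyclohexane-1,2,4,5-tetraone. It holds two vicinal dicarbonyl pairs (C1/C2 and C4/C5) separated by the two C–H acidic carbons C3 (methyl) and C6 (pentadecenyl).
- Retrosynthesis cuts C2–C3 and C6–C1. C1/C2 leave as diethyl oxalate, and C3–C4–C5–C6 with both side chains remain as the open-chain 1,2-diketone (Z)-icos-15-ene-3,4-dione.
- The diketone is cut at both CO–C bonds of its dicarbonyl unit, giving the bis-Weinreb amide of oxalic acid, a (Z)-hexadec-11-enyl Grignard reagent and ethyllithium.
- Forward: alcohol to bromide; chain and ethyl group joined to the C2 dicarbonyl unit in one pot; the only ring closed last by a double Claisen condensation with oxalate. The ring arrives at the quinone oxidation level, so no redox step and no protecting group are needed.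
- Stereochemistry: there is no stereocentre. The (Z)-alkene is bought with the starting alcohol, is isolated from all reacting sites, and is never touched.

Key step: step 3

Assumption: the target is achiral, so "single enantiomer" reduces to the (Z)-alkene geometry, taken from commercial (Z)-hexadec-11-en-1-ol (a pheromone component) of high isomeric purity.

**Route**

Step 1
Reactants: 1 (Z)-hexadec-11-en-1-ol
Product: 2 (Z)-1-bromohexadec-11-ene
Conditions: CBr4, PPh3, CH2Cl2, 0 °C → rt
Reagents that add atoms: carbon tetrabromide, BrC(Br)(Br)Br
Why: Appel reaction; SN2 displacement of the alkoxyphosphonium at a primary carbon under neutral conditions should leave the remote Z alkene unchanged.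

Step 2
Reactants: 2 (Z)-1-bromohexadec-11-ene; 3 N,N'-dimethoxy-N,N'-dimethyloxamide; 4 ethyllithium
Product: 8 (Z)-icos-15-ene-3,4-dione, via Grignard reagent 5 (not isolated), via mono-adduct 6 (not isolated), via bis-adduct 7 (not isolated)
Conditions: Mg, cat. I2, THF, 40 °C; add to 3 (1.05 equiv), THF, −78 → 0 °C; EtLi 4 (2.5 equiv), −78 → 0 °C; 1 M HCl, 0 °C
Reagents that add atoms: none
Why: Weinreb ketone synthesis applied twice to the oxalic bis-Weinreb amide; the Grignard reagent should add once and stop at the N–O-chelated tetrahedral intermediate, which masks that carbonyl while the more nucleophilic ethyllithium adds to the remaining amide, and both hemiaminals collapse to the 1,2-diketone only on acidic work-up.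

Step 3
Reactants: 8 (Z)-icos-15-ene-3,4-dione; 9 diethyl oxalate
Product: 12 2,5-dihydroxy-3-methyl-6-[(Z)-pentadec-10-en-1-yl]cyclohexa-2,5-diene-1,4-dione, via ethoxalyl diketone 10 (not isolated), via disodium quinonediolate 11 (not isolated)
Conditions: NaOEt (3.5 equiv), 9 (2 equiv), EtOH–THF, slow addition of 8 at 0 °C, then 60 °C, Ar; 1 M HCl
Reagents that add atoms: none
Why: Proposed new method: ethoxide reversibly enolises one α-CH2 of the 1,2-diketone (C2 or C5 of 8), and this carbon is C-acylated by one ester group of diethyl oxalate (crossed Claisen condensation) to give the ethoxalyl diketone 10. The second α-carbon then attacks the remaining ester carbonyl in a 6-(enolendo)-exo-trig Dieckmann-type closure, which makes the second C–C bond and the only ring; the resulting cyclohexane-1,2,4,5-tetraone is already at the quinone oxidation level, is held as its doubly enolised disodium salt 11, and gives 12 on acidification. The closest known reaction types are the base-mediated self-condensation of two α-keto esters RCH2COCO2R' to symmetrical 3,6-dialkyl-2,5-dihydroxybenzoquinones and the double Claisen condensation of dialkyl ketones with dialkyl oxalates to cyclopentane-1,2,4-triones; the extension argued here is the cross-condensation of an unsymmetrical aliphatic 1,2-diketone with an oxalate, which places methyl and pentadecenyl on the ring without a statistical mixture because both come from one diketone. No stereocentre is formed, and the isolated Z alkene is inert to alkoxide. The step needs crossed Claisen acylation to win over self-aldol condensation and benzilic ester rearrangement of the diketone, and ring closure to win over oligomerisation; slow addition of 8 to excess oxalate, the reversibility of all Claisen and aldol steps in NaOEt/EtOH, and the stability of the vinylogous-carboxylate dianion 11 as thermodynamic sink should secure this. Only a six-membered ring can form, because the two nucleophilic carbons of 8 are 1,4-related and the two ester carbons of 9 are 1,2-related.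

**Compound list**

1 | (Z)-hexadec-11-en-1-ol | CCCC/C=C\CCCCCCCCCCO | starting material
2 | (Z)-1-bromohexadec-11-ene | CCCC/C=C\CCCCCCCCCCBr | intermediate
3 | N,N'-dimethoxy-N,N'-dimethyloxamide | CON(C)C(=O)C(=O)N(C)OC | starting material
4 | ethyllithium | [Li]CC | starting material
5 | (Z)-hexadec-11-enylmagnesium bromide | CCCC/C=C\CCCCCCCCCC[Mg]Br | intermediate
6 | bromomagnesium alkoxide of (Z)-2-hydroxy-N-methoxy-2-[methoxy(methyl)amino]-N-methyloctadec-13-enamide (mono-adduct) | CCCC/C=C\CCCCCCCCCCC(O[Mg]Br)(N(C)OC)C(=O)N(C)OC | intermediate
7 | mixed bromomagnesium/lithium dialkoxide of (Z)-3,4-bis[methoxy(methyl)amino]icos-15-ene-3,4-diol (bis-adduct) | CCCC/C=C\CCCCCCCCCCC(O[Mg]Br)(N(C)OC)C(CC)(O[Li])N(C)OC | intermediate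
8 | (Z)-icos-15-ene-3,4-dione | CCCC/C=C\CCCCCCCCCCC(=O)C(=O)CC | intermediate
9 | diethyl oxalate | CCOC(=O)C(=O)OCC | starting material
10 | ethyl (Z)-3-methyl-2,4,5-trioxohenicos-16-enoate (present as its sodium enolate) | CCCC/C=C\CCCCCCCCCCC(=O)C(=O)C(C)C(=O)C(=O)OCC | intermediate
11 | disodium 2-methyl-3,6-dioxo-5-[(Z)-pentadec-10-en-1-yl]cyclohexa-1,4-diene-1,4-diolate | CCCC/C=C\CCCCCCCCCC1=C([O-])C(=O)C(C)=C([O-])C1=O.[Na+].[Na+] | intermediate
12 | 2,5-dihydroxy-3-methyl-6-[(Z)-pentadec-10-en-1-yl]cyclohexa-2,5-diene-1,4-dione | CCCC/C=C\CCCCCCCCCC1=C(O)C(=O)C(C)=C(O)C1=O | target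

**Totals**

Total step count: 3. Longest linear sequence: 3 steps (1 → 2 → 8 → 12).

**Steps most likely to fail**

1. Step 3 (proposed new method). The diketone may be consumed by self-aldol condensation or benzilic ester rearrangement faster than it is acylated, or the mono-acylated intermediate may fail to close and oligomerise instead. The fallback uses the known self-condensation of α-keto esters in its crossed form. It sets out from bromide 2 and comes back at 12. Bromide 2 is converted to the Grignard reagent 5 as in step 2 and added inversely to excess diethyl oxalate 9 in THF at −78 °C, which should give ethyl (Z)-2-oxooctadec-13-enoate F1. F1 is then condensed with an excess of commercial ethyl 2-oxobutanoate (CCC(=O)C(=O)OCC) under NaOEt in EtOH/Et2O and acidified. The excess of the cheap partner should steer F1 into the crossed ring closure, and 12 would be separated from the short-chain symmetrical self-condensation product by its lipophilicity.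

2. Step 2. The mono-adduct may collapse early and expose a ketone to over-addition, the second addition to the deactivated amide may stall, or Wurtz coupling may occur during Grignard formation. The fallback reverses the polarity so that the chain is the electrophile (Corey–Seebach umpolung). It sets out from bromide 2 and comes back at 8. 2-Lithio-1,3-dithiane (1,3-dithiane, n-BuLi, THF, −30 °C) is alkylated with 2 to give 2-[(Z)-hexadec-11-en-1-yl]-1,3-dithiane F2. F2 is lithiated again (n-BuLi, THF, −30 °C) and acylated with N-methoxy-N-methylpropanamide to give 1-{2-[(Z)-hexadec-11-en-1-yl]-1,3-dithian-2-yl}propan-1-one F3. Removal of the dithiane from F3 (MeI, CaCO3, MeCN–H2O, 45 °C) should give diketone 8.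

3. Step 1. Traces of HBr or bromine radicals may erode the Z geometry, and the phosphine oxide may be hard to remove from a non-polar oil. The fallback replaces the in-situ oxyphosphonium activation by an isolated sulfonate and a separate halide displacement, with no phosphine. It sets out from alcohol 1 and comes back at 2. Alcohol 1 is mesylated (MsCl, Et3N, CH2Cl2, 0 °C) to give (Z)-hexadec-11-en-1-yl methanesulfonate F4, and F4 is treated with LiBr in acetone at reflux (Finkelstein-type SN2) to give bromide 2.

**Further compounds**

F1 | step 3 | ethyl (Z)-2-oxooctadec-13-enoate | CCCC/C=C\CCCCCCCCCCC(=O)C(=O)OCC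
F2 | step 2 | 2-[(Z)-hexadec-11-en-1-yl]-1,3-dithiane | CCCC/C=C\CCCCCCCCCCC1SCCCS1
F3 | step 2 | 1-{2-[(Z)-hexadec-11-en-1-yl]-1,3-dithian-2-yl}propan-1-one | CCCC/C=C\CCCCCCCCCCC1(C(=O)CC)SCCCS1
F4 | step 1 | (Z)-hexadec-11-en-1-yl methanesulfonate | CCCC/C=C\CCCCCCCCCCOS(C)(=O)=O
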